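## Analysis of the target

Locants used throughout are C1–C16 for the acyl chain (C1 amide carbonyl, C4=C5, C7–OMe, C9–Me), C1'' (carbinol), C2'' (N-bearing) and C3'' (CH2OMe) for the linker, and C1' (C=O), C2' (bears C1''), C3' (=CH), C4' (CHMe), C5' (CHOH) and C6' (CMe2) for the ring. The target is a secondary amide that joins a C16 fatty acid to a C3 amino-alcohol linker, which is bonded through C1'' to C2' of the only ring, a cyclohex-2-enone. It carries six stereocentres in three isolated pairs, C7 (R)/C9 (S) as a 1,3-anti pair on a flexible chain, C1'' (S)/C2'' (R) as an anti 1,2-amino alcohol and C4' (S)/C5' (R) trans on the ring, and no pair can relay its configuration to another, so each must be set on its own. The head group is formally the adduct of an α-amino aldehyde with C2' of a fully substituted enone. Two features of the ring drive the plan: the quaternary C6' lies between the C1' carbonyl and the C5' carbinol (a 2,2-dimethyl-1,3-dioxygenated unit), and C2' is a single carbon between C1' and C3', so that deleting it leaves a five-membered ring whose oxygen pattern is that of the symmetric dione 15. The sensitive groups are the β-hydroxy ketone C5'–C6'–C1' (retro-aldol under base), C4'–H γ to the enone (epimerization, or vinylogous loss of the C5' oxygen, through the dienolate), the enone as Michael acceptor, the free amine at C2'', which is γ to the C1' ketone (cyclic imine), and the C4=C5 E-alkene, which rules out late hydrogenation. The hard parts are a ring that six-membered precursors do not map onto (the methyl group sits γ to the carbonyl and next to the carbinol) and the C2'–C1'' bond with control at C1''.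

## Retrosynthetic reasoning

**Amide N–C1.** Cutting the amide of 28 gives acid 14 and the ammonium salt 27. This is the most convergent cut and keeps the valuable acid for the last step. The forward reaction must acylate nitrogen faster than the free amine can condense with the C1' ketone.

**C2'–C1'' bond.** 27 comes from the protected adduct 26, which is cut between C2' and C1'' into bromoenone 22 and the serine-derived aldehyde 25. The C3'' methyl ether and the C2'' configuration are bought with 23, so no late O-methylation is needed. The forward Nozaki–Hiyama–Kishi coupling needs no ketone protection and no base; it has to set C1'' anti to C2'' under Felkin–Anh control.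

**C1'–C2' and C2'–C3' bonds (key disconnection).** C2' with its bromine is removed from 22. What is left is the cyclopentene silyl enol ether 20, in which C1' and C3' are directly bonded. Forward, a [2+1] carbene addition turns 20 into the gem-dibromocyclopropane 21, whose strain-driven opening inserts C2' and delivers the enone, the halogen handle and the six-membered ring in one operation. The cut is made here because the five-membered precursor is what places the C4' methyl and the C5' oxygen correctly; a six-membered precursor does not.

**C4'–CH3 bond and the C3' enolate.** 20 is the trapped enolate of a cuprate addition to cyclopentenone 19. The C5' silyloxy group directs the methyl group trans, which sets C4'. Because C6' is quaternary the enolate cannot equilibrate, so the silyl enol ether is regiodefined.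

**C5' stereocentre.** 19 comes by dehydrogenation (through 18) from silyl ether 17, and 17 from hydroxy ketone 16. 16 is the product of an enantioselective mono-reduction of the mirror-symmetric dione 15. All ring chirality therefore stems from one desymmetrization, without resolution.

**Aldehyde 25.** It is the reduction product of Weinreb amide 24, made from commercial 23.

**Acid 14: C5–C6 bond and the alkene.** 14 is the O-methylation product (through 13) of hydroxy acid 12. The E-alkene of 12 comes from the alkyne of 11 by dissolving-metal reduction, so its geometry is set by mechanism and not by an olefination ratio. 11 is cut at C5–C6 into the dianion 10 of the alkynoic acid 9 and epoxide 8, which carries C7.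

**Epoxide 8.** C7 is set by catalyst-controlled α-chlorination of aldehyde 5 (through 6 and 7) and epoxide closure with inversion. 5 is the ozonolysis product (through 4) of alkene 3, and 3 comes from the chiral-pool bromide 1 and Grignard reagent 2. C9 is thus bought, not made.

## Alternatives that were turned down

Alternative 1: the textbook route. Disconnection of C2'–C1'' by a direct Morita–Baylis–Hillman reaction between the preformed six-membered enone A1 and the amide aldehyde A2. The forward key step is an amine- or phosphine-catalysed coupling. It was turned down for three reasons. First, the Lewis base must add at C3', next to the C4' methyl, of an enone whose carbonyl is flanked by the quaternary C6'; such cyclic enones react very slowly and tend to dimerize. Second, A2 has an acidic C2''–H between the acylamino group and the aldehyde; it epimerizes under the basic catalyst, and the reversible aldol step gives little control at C1''. Third, A1 is not cheap: from a six-membered 2,2-dimethyl-1,3-dione the methyl group must enter next to the future carbinol and the enone must be built on the other carbonyl, a protect/alkylate/reduce/oxidize/dehydrogenate relay of about eight steps, with C4' set only by relay.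

Alternative 2: the biosynthesis-like route. Disconnection of C2'=C3' by an intramolecular Knoevenagel-type aldol condensation of the open-chain keto aldehyde A3. The forward key step is a 6-(enolendo)-exo-trig aldol followed by dehydration; enolization of C1' can only go toward C2' because C6' is quaternary. It was turned down because A3 holds two β-hydroxy ketone units (C1''–C2'–C1' and C5'–C6'–C1'). The enolate at C2' can expel the C1'' hydroxyl before it cyclizes, the final dehydration can run toward C1'' instead of C3', retro-aldol cleavage at C5'–C6' is open, and C4' is α to the aldehyde and epimerizes. A3 also needs five stereocentres assembled on an acyclic chain by several aldol events, which costs more steps than the whole head group of the chosen route.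

Alternative 3: ring-closing metathesis. Disconnection of C2'=C3' in the acyclic dienone A4, with a second-generation Grubbs catalyst as the forward key step. A4 would come from a syn-crotylation (C4'/C5'), construction of the C1' vinyl ketone, and a Morita–Baylis–Hillman reaction of that acyclic ketone with 25. It was turned down because the C1'' selectivity problem is only moved, not solved. The metathesis must join a 1,1-disubstituted electron-poor alkene next to a quaternary centre. The sequence is four to five steps longer than the ring expansion, and no step does more than one job.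

Key step: step 11

Assumption: in steps 3 and 7 the catalyst enantiomer named is the one that the accepted enamine and oxazaborolidine models predict to give the configuration drawn; if the opposite sense is found, the mirror-image catalyst is used.

## Route

Step 1
Reactants: 1 (6R)-8-bromo-2,6-dimethyloct-2-ene ((R)-citronellyl bromide); 2 pentylmagnesium bromide
Product: 3 (6S)-2,6-dimethyltridec-2-ene
Conditions: Li2CuCl4 (3 mol %), THF, −20 °C → rt
Reagents that add atoms: none
Why: Kochi-type copper-catalysed sp3–sp3 coupling of a primary bromide with a primary Grignard reagent; the stereocentre is two carbons from the reacting carbon and is untouched (the descriptor changes from R to S only because the priorities of the two arms are exchanged).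

Step 2
Reactants: 3
Product: 5 (4S)-4-methylundecanal, via ozonide 4 (not isolated)
Conditions: O3, CH2Cl2, −78 °C; then PPh3, −78 °C → rt
Reagents that add atoms: ozone (O=[O+][O-])
Why: Ozonolysis with reductive work-up of the only alkene; the trisubstituted alkene loses acetone and leaves the aldehyde that carries C6–C16.

Step 3
Reactants: 5
Product: 8 (2R)-2-[(2S)-2-methylnonyl]oxirane, via chloroaldehyde 6 (not isolated), via chlorohydrin 7 (not isolated)
Conditions: N-chlorosuccinimide, (2R,5R)-2,5-diphenylpyrrolidine (10 mol %), CH2Cl2, 0 °C → rt; then NaBH4, MeOH, 0 °C; then KOH, EtOH/H2O, rt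
Reagents that add atoms: none
Why: Enamine-catalysed α-chlorination sets C7 under catalyst control (the remote C9 methyl should have little influence), reduction in the same flask prevents epimerization of the labile α-chloro aldehyde, and the alkoxide closes the epoxide by intramolecular SN2 with inversion, so the (2S)-chloride should give the (2R)-epoxide.

Step 4
Reactants: 8; 9 pent-4-ynoic acid
Product: 11 (7R,9S)-7-hydroxy-9-methylhexadec-4-ynoic acid, via dilithio acid 10 (not isolated)
Conditions: 9, n-BuLi (2 equiv per 9), THF/HMPA, −78 → 0 °C; then 8, 0 °C → rt; HCl (aq) work-up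
Reagents that add atoms: none
Why: SN2 opening of a terminal epoxide at its CH2 carbon by a lithium acetylide (the carboxylate is masked as its lithium salt) forms C5–C6; the C7–O bond is not touched, so C7 keeps its configuration.

Step 5
Reactants: 11
Product: 12 (4E,7R,9S)-7-hydroxy-9-methylhexadec-4-enoic acid
Conditions: Na, NH3 (l), THF, −33 °C; NH4Cl
Reagents that add atoms: none
Why: Dissolving-metal reduction of an internal alkyne proceeds through the trans vinyl radical and anion and should give the E-alkene; the carboxylate and alkoxide are inert and the oxygen at C7 is not β to the vinyl anion, so it cannot be expelled.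

Step 6
Reactants: 12
Product: 14 (4E,7R,9S)-7-methoxy-9-methylhexadec-4-enoic acid, via methyl ester 13 (not isolated)
Conditions: NaH, MeI, THF/DMF, 0 °C → rt; then LiOH, H2O/MeOH, rt; HCl (aq) work-up
Reagents that add atoms: iodomethane (CI); lithium hydroxide ([Li+].[OH-])
Why: Williamson methylation of the C7 alkoxide (the carboxylate is esterified at the same time) followed by saponification in the same flask; no stereocentre or the isolated alkene is affected.

Step 7
Reactants: 15 2,2-dimethylcyclopentane-1,3-dione
Product: 16 (3R)-3-hydroxy-2,2-dimethylcyclopentan-1-one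
Conditions: (S)-2-methyl-CBS-oxazaborolidine (20 mol %), BH3·SMe2 (0.6 equiv), THF, −40 °C; MeOH
Reagents that add atoms: none
Why: Corey–Bakshi–Shibata mono-reduction desymmetrizes the mirror-symmetric dione; with the quaternary carbon as the large substituent the (S)-catalyst is expected to give the (R)-carbinol (future C5'), and the second carbonyl of the product borinate is reduced more slowly.

Step 8
Reactants: 16
Product: 17 (3R)-2,2-dimethyl-3-(triethylsilyloxy)cyclopentan-1-one
Conditions: Et3SiCl, imidazole, DMF, 0 °C → rt
Reagents that add atoms: chlorotriethylsilane (CC[Si](Cl)(CC)CC)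
Why: Standard silylation; the triethylsilyl ether blocks retro-aldol cleavage, later directs the cuprate, and can be removed by the same acid that removes the Boc group.

Step 9
Reactants: 17
Product: 19 (4R)-5,5-dimethyl-4-(triethylsilyloxy)cyclopent-2-en-1-one, via silyl enol ether 18 (not isolated)
Conditions: lithium diisopropylamide, Me3SiCl, THF, −78 °C; then Pd(OAc)2 (10 mol %), O2 (1 atm), DMSO, 40 °C
Reagents that add atoms: none
Why: Saegusa–Ito dehydrogenation through the trimethylsilyl enol ether; only one α-carbon bears hydrogen because the other is quaternary, so the regiochemistry is fixed and the silyloxy group is not β to the enolate carbon.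

Step 10
Reactants: 19
Product: 20 triethyl{[(1R,2S)-2,5,5-trimethyl-4-(trimethylsilyloxy)cyclopent-3-en-1-yl]oxy}silane
Conditions: Me2CuLi (from MeLi and CuI, 1.5 equiv), Me3SiCl (3 equiv), THF, −78 °C; Et3N quench
Reagents that add atoms: lithium dimethylcuprate ([Li+].C[Cu-]C); chlorotrimethylsilane (C[Si](C)(C)Cl)
Why: Gilman cuprate conjugate addition with in situ O-silylation; the methyl group adds to the face opposite the adjacent silyloxy group (as in 4-silyloxycyclopentenones generally), which sets C4' trans to C5', and the enolate is trapped where it forms.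

Step 11
Reactants: 20
Product: 22 (4S,5R)-2-bromo-4,6,6-trimethyl-5-(triethylsilyloxy)cyclohex-2-en-1-one, via dibromocyclopropane 21 (not isolated)
Conditions: CHBr3 (1.5 equiv), KOtBu (1.3 equiv), pentane, −30 → 0 °C; filter; then toluene, 60 °C
Reagents that add atoms: bromoform (BrC(Br)Br)
Why: KOtBu deprotonates bromoform and α-elimination of bromide gives singlet dibromocarbene, which adds in a concerted [2+1] fashion to the electron-rich enol ether double bond of 20 (its only alkene) to give 21. On warming, the endo C–Br bond ionizes in concert with disrotatory opening of the strained bond shared by the three- and five-membered rings (cyclopropyl-to-allyl cation, assisted by the oxygen at C1'), and bromide removes the trimethylsilyl group from the oxocarbenium ion to give 22. The closest known reaction type is the dihalocarbene ring expansion of cyclic trimethylsilyl enol ethers to 2-halocycloalk-2-enones one carbon larger. The three-membered ring is closed by the [2+1] addition; the six-membered ring is not closed by a new bond but arises when the former C1'–C3' bond breaks, so that C2' ends up between C1' and C3' with its bromine in place. No new stereocentre remains: the two transient bridgehead centres are destroyed, so both faces of carbene attack converge on 22, and C4' and C5' are spectators carried over from 20. The selectivity needed is cleavage of the internal and not a peripheral cyclopropane bond; the bicyclic frame, which allows only the disrotatory mode in which the two ring bonds turn inward and which goes with loss of the endo bromide, and the donor oxygen at C1' secure it. Base is kept below the amount of bromoform so that the γ-hydrogen at C4' of 22 is not removed.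

Step 12
Reactants: 23 (2R)-2-[(tert-butoxycarbonyl)amino]-3-methoxypropanoic acid (N-Boc-O-methyl-D-serine)
Product: 24 tert-butyl N-[(2R)-3-methoxy-1-[methoxy(methyl)amino]-1-oxopropan-2-yl]carbamate
Conditions: MeNHOMe·HCl, EDC·HCl, HOBt, N-methylmorpholine, CH2Cl2, 0 °C → rt
Reagents that add atoms: N,O-dimethylhydroxylamine hydrochloride (CNOC.Cl)
Why: Carbodiimide amidation to the Weinreb amide; urethane-protected amino acids do not racemize under these conditions.

Step 13
Reactants: 24
Product: 25 tert-butyl N-[(2R)-1-methoxy-3-oxopropan-2-yl]carbamate
Conditions: LiAlH4, THF, −20 °C; KHSO4 (aq); used at once without chromatography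
Reagents that add atoms: none
Why: Weinreb amide reduction stops at the chelated tetrahedral intermediate, which gives the aldehyde only on acidic quench; cold, non-basic handling should preserve C2''.

Step 14
Reactants: 22; 25
Product: 26 tert-butyl N-[(1S,2R)-1-hydroxy-3-methoxy-1-[(3S,4R)-3,5,5-trimethyl-6-oxo-4-(triethylsilyloxy)cyclohex-1-en-1-yl]propan-2-yl]carbamate
Conditions: CrCl2 (4 equiv), NiCl2 (2 mol %), DMF, rt; 25 in excess (1.5 equiv)
Reagents that add atoms: none
Why: Nozaki–Hiyama–Kishi coupling: nickel inserts into the activated vinylic C–Br bond, the alkenyl group passes to chromium and adds to the aldehyde only, so the ketone needs no protection and no base touches C4' or C2''. In the strongly coordinating solvent the addition should follow the Felkin–Anh model with the carbamate nitrogen as the polar group, which gives the anti (1S,2R) amino alcohol; the epimer at C1'' is removed by chromatography.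

Step 15
Reactants: 26
Product: 27 (4S,5R)-2-[(1S,2R)-2-amino-1-hydroxy-3-methoxypropyl]-5-hydroxy-4,6,6-trimethylcyclohex-2-en-1-one hydrochloride
Conditions: HCl (4 M in dioxane), MeOH, 0 °C → rt; evaporate
Reagents that add atoms: hydrogen chloride (Cl)
Why: Acidolysis removes the Boc group and the triethylsilyl ether together, and the amine is isolated as its hydrochloride, the chloride coming from the acid; the amine stays protonated and cannot attack the C1' ketone or the enone, and the β-hydroxy ketone cannot dehydrate because C6' bears no hydrogen.

Step 16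
Reactants: 27; 14
Product: 28 (4E,7R,9S)-N-[(1S,2R)-1-hydroxy-1-[(3S,4R)-4-hydroxy-3,5,5-trimethyl-6-oxocyclohex-1-en-1-yl]-3-methoxypropan-2-yl]-7-methoxy-9-methylhexadec-4-enamide (target)
Conditions: EDC·HCl, HOBt, iPr2NEt (added last, slowly), CH2Cl2/DMF, 0 °C
Reagents that add atoms: none
Why: Carbodiimide/HOBt amide coupling; the amine is released only in the presence of the active ester, so N-acylation should outrun cyclization, and the two hindered secondary alcohols are not acylated by an HOBt ester under these conditions.

## Compound list

1 | (6R)-8-bromo-2,6-dimethyloct-2-ene ((R)-citronellyl bromide) | BrCC[C@H](C)CCC=C(C)C | starting material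
2 | pentylmagnesium bromide | CCCCC[Mg]Br | starting material
3 | (6S)-2,6-dimethyltridec-2-ene | CCCCCCC[C@H](C)CCC=C(C)C | intermediate
4 | 3,3-dimethyl-5-[(3S)-3-methyldecyl]-1,2,4-trioxolane (ozonide of 3) | CCCCCCC[C@H](C)CCC1OOC(C)(C)O1 | intermediate
5 | (4S)-4-methylundecanal | CCCCCCC[C@H](C)CCC=O | intermediate
6 | (2S,4S)-2-chloro-4-methylundecanal | CCCCCCC[C@H](C)C[C@@H](C=O)Cl | intermediate
7 | (2S,4S)-2-chloro-4-methylundecan-1-ol | CCCCCCC[C@H](C)C[C@@H](CO)Cl | intermediate
8 | (2R)-2-[(2S)-2-methylnonyl]oxirane | CCCCCCC[C@H](C)C[C@H]1OC1 | intermediate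
9 | pent-4-ynoic acid | C#CCCC(=O)O | starting material
10 | lithium 5-lithiopent-4-ynoate (dilithio acid from 9) | [Li+].[Li+].[C-]#CCCC(=O)[O-] | intermediate
11 | (7R,9S)-7-hydroxy-9-methylhexadec-4-ynoic acid | CCCCCCC[C@H](C)C[C@H](CC#CCCC(=O)O)O | intermediate
12 | (4E,7R,9S)-7-hydroxy-9-methylhexadec-4-enoic acid | CCCCCCC[C@H](C)C[C@H](C/C=C/CCC(=O)O)O | intermediate
13 | methyl (4E,7R,9S)-7-methoxy-9-methylhexadec-4-enoate | CCCCCCC[C@H](C)C[C@H](C/C=C/CCC(=O)OC)OC | intermediate
14 | (4E,7R,9S)-7-methoxy-9-methylhexadec-4-enoic acid | CCCCCCC[C@H](C)C[C@H](C/C=C/CCC(=O)O)OC | intermediate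
15 | 2,2-dimethylcyclopentane-1,3-dione | CC1(C)C(=O)CCC1=O | starting material
16 | (3R)-3-hydroxy-2,2-dimethylcyclopentan-1-one | O=C1CC[C@@H](O)C1(C)C | intermediate
17 | (3R)-2,2-dimethyl-3-(triethylsilyloxy)cyclopentan-1-one | O=C1CC[C@@H](O[Si](CC)(CC)CC)C1(C)C | intermediate
18 | triethyl{[(1R)-2,2-dimethyl-3-(trimethylsilyloxy)cyclopent-3-en-1-yl]oxy}silane | C[Si](C)(C)OC1=CC[C@@H](O[Si](CC)(CC)CC)C1(C)C | intermediate
19 | (4R)-5,5-dimethyl-4-(triethylsilyloxy)cyclopent-2-en-1-one | O=C1C=C[C@@H](O[Si](CC)(CC)CC)C1(C)C | intermediate
20 | triethyl{[(1R,2S)-2,5,5-trimethyl-4-(trimethylsilyloxy)cyclopent-3-en-1-yl]oxy}silane | C[Si](C)(C)OC1=C[C@H](C)[C@@H](O[Si](CC)(CC)CC)C1(C)C | intermediate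
21 | 6,6-dibromo-2,2,4-trimethyl-3-(triethylsilyloxy)-1-(trimethylsilyloxy)bicyclo[3.1.0]hexane (3,4-trans; both cyclopropane faces) | C[Si](C)(C)OC12C(Br)(Br)C1[C@H](C)[C@@H](O[Si](CC)(CC)CC)C2(C)C | intermediate
22 | (4S,5R)-2-bromo-4,6,6-trimethyl-5-(triethylsilyloxy)cyclohex-2-en-1-one | O=C1C(Br)=C[C@H](C)[C@@H](O[Si](CC)(CC)CC)C1(C)C | intermediate
23 | (2R)-2-[(tert-butoxycarbonyl)amino]-3-methoxypropanoic acid | CC(C)(C)OC(=O)N[C@H](COC)C(=O)O | starting material
24 | tert-butyl N-[(2R)-3-methoxy-1-[methoxy(methyl)amino]-1-oxopropan-2-yl]carbamate | CC(C)(C)OC(=O)N[C@H](COC)C(=O)N(C)OC | intermediate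
25 | tert-butyl N-[(2R)-1-methoxy-3-oxopropan-2-yl]carbamate | CC(C)(C)OC(=O)N[C@H](COC)C=O | intermediate
26 | tert-butyl N-[(1S,2R)-1-hydroxy-3-methoxy-1-[(3S,4R)-3,5,5-trimethyl-6-oxo-4-(triethylsilyloxy)cyclohex-1-en-1-yl]propan-2-yl]carbamate | CC(C)(C)OC(=O)N[C@H](COC)[C@@H](O)C1=C[C@H](C)[C@@H](O[Si](CC)(CC)CC)C(C)(C)C1=O | intermediate
27 | (4S,5R)-2-[(1S,2R)-2-amino-1-hydroxy-3-methoxypropyl]-5-hydroxy-4,6,6-trimethylcyclohex-2-en-1-one hydrochloride | Cl.N[C@H](COC)[C@@H](O)C1=C[C@H](C)[C@@H](O)C(C)(C)C1=O | intermediate
28 | (4E,7R,9S)-N-[(1S,2R)-1-hydroxy-1-[(3S,4R)-4-hydroxy-3,5,5-trimethyl-6-oxocyclohex-1-en-1-yl]-3-methoxypropan-2-yl]-7-methoxy-9-methylhexadec-4-enamide | CCCCCCC[C@H](C)C[C@H](C/C=C/CCC(=O)N[C@H](COC)[C@@H](O)C1=C[C@H](C)[C@@H](O)C(C)(C)C1=O)OC | target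

## Step count and risk

Total step count: 16. Longest linear sequence: 8 steps (15 → 28 through steps 7–11 and 14–16). The acid branch is 7 steps (steps 1–6 and 16) and the aldehyde branch 2 steps before it joins.

**Step 11 (key step).** Three processes can spoil it. The alkoxide base can desilylate the enol ether before the carbene is captured, which returns the saturated ketone on work-up. Residual base can remove the γ-hydrogen at C4' of the product, which leads to epimerization or vinylogous loss of the C5' silyloxy group. The bromotrimethylsilane set free can exchange with the triethylsilyl ether during the thermal opening.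
Fallback: it sets out from 20 and comes back at 26. Cyclopropanation of 20 with Et2Zn/CH2I2 should give the silyloxycyclopropane F1. Oxidative opening of its internal bond with FeCl3 in DMF should give the ring-expanded β-chloro ketone F2, and NaOAc in MeOH should eliminate HCl to the enone F3. α-Iodination with I2/pyridine should give the iodoenone F4, which takes the place of 22 in the coupling with 25 under the conditions of step 14 and gives 26. This is a carbene-free, base-free ring expansion and also supplies the more reactive halide.

**Step 14.** Chelation of chromium by the carbamate N–H can compete with Felkin–Anh attack, so that facial selectivity at the aldehyde is poor or reversed. The aldehyde can epimerize at C2'' before it is consumed. Oxidative addition into the vinylic bromide can be slow.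
Fallback: it sets out from 22 and 25 and comes back at 26. If the coupling gives mainly the C1'' epimer F5, it is converted into its methanesulfonate F6 (Ms2O, 2,6-lutidine). On warming, the Boc carbonyl oxygen displaces the sulfonate intramolecularly with inversion and loses isobutene to give the 4,5-cis oxazolidinone F7. Re-acylation on nitrogen (Boc2O, DMAP) gives the N-Boc oxazolidinone F8, and Cs2CO3 in MeOH opens the activated ring to return 26 with the correct C1''. The centre is thus corrected by neighbouring-group inversion instead of by the addition itself.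

**Step 16.** When the amine of 27 is set free, condensation with the γ-placed C1' ketone to a five-membered cyclic imine, or intermolecular aza-Michael addition to the enone, can compete with acylation.
Fallback: it sets out from 26 and 14 and comes back at 28. The C1'' hydroxyl of 26 is esterified with 14 (EDC, DMAP) to give the ester F9. HCl in dioxane/MeOH removes the Boc and silyl groups to give the ammonium ester F10. Neutralization (NaHCO3, THF/H2O) should trigger O→N acyl migration through a five-membered cyclic intermediate and deliver 28, so the amine is acylated intramolecularly the moment it is free.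

**Step 4.** The dilithio species 10 may aggregate and react sluggishly with the epoxide, or the carboxylate oxygen may open the epoxide instead of the acetylide carbon.
Fallback: it sets out from 8 and comes back at 14. The lithium acetylide of tert-butyl(dimethyl)(pent-4-yn-1-yloxy)silane (n-BuLi, BF3·OEt2, THF, −78 °C) opens 8 to give the homopropargylic alcohol F11. NaH/MeI gives the methyl ether F12, and Na in liquid NH3 gives the E-alkene F13. CrO3/H2SO4 in acetone cleaves the primary silyl ether and oxidizes the alcohol to the acid 14. The carboxyl group is thus carried as a protected alcohol through the C–C bond formation.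

## Further compounds

F1 | step 11 | 2,2,4-trimethyl-3-(triethylsilyloxy)-1-(trimethylsilyloxy)bicyclo[3.1.0]hexane (3,4-trans) | C[Si](C)(C)OC12CC1[C@H](C)[C@@H](O[Si](CC)(CC)CC)C2(C)C
F2 | step 11 | 3-chloro-4,6,6-trimethyl-5-(triethylsilyloxy)cyclohexan-1-one (4,5-trans) | O=C1CC(Cl)[C@H](C)[C@@H](O[Si](CC)(CC)CC)C1(C)C
F3 | step 11 | (4S,5R)-4,6,6-trimethyl-5-(triethylsilyloxy)cyclohex-2-en-1-one | O=C1C=C[C@H](C)[C@@H](O[Si](CC)(CC)CC)C1(C)C
F4 | step 11 | (4S,5R)-2-iodo-4,6,6-trimethyl-5-(triethylsilyloxy)cyclohex-2-en-1-one | O=C1C(I)=C[C@H](C)[C@@H](O[Si](CC)(CC)CC)C1(C)C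
F5 | step 14 | tert-butyl N-[(1R,2R)-1-hydroxy-3-methoxy-1-[(3S,4R)-3,5,5-trimethyl-6-oxo-4-(triethylsilyloxy)cyclohex-1-en-1-yl]propan-2-yl]carbamate (C1'' epimer of 26) | CC(C)(C)OC(=O)N[C@H](COC)[C@H](O)C1=C[C@H](C)[C@@H](O[Si](CC)(CC)CC)C(C)(C)C1=O
F6 | step 14 | methanesulfonate of F5 at C1'' | CC(C)(C)OC(=O)N[C@H](COC)[C@H](OS(C)(=O)=O)C1=C[C@H](C)[C@@H](O[Si](CC)(CC)CC)C(C)(C)C1=O
F7 | step 14 | (4R,5S)-4-(methoxymethyl)-5-[(3S,4R)-3,5,5-trimethyl-6-oxo-4-(triethylsilyloxy)cyclohex-1-en-1-yl]-1,3-oxazolidin-2-one | O=C1N[C@H](COC)[C@@H](O1)C1=C[C@H](C)[C@@H](O[Si](CC)(CC)CC)C(C)(C)C1=O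
F8 | step 14 | tert-butyl (4R,5S)-4-(methoxymethyl)-2-oxo-5-[(3S,4R)-3,5,5-trimethyl-6-oxo-4-(triethylsilyloxy)cyclohex-1-en-1-yl]-1,3-oxazolidine-3-carboxylate | O=C1N(C(=O)OC(C)(C)C)[C@H](COC)[C@@H](O1)C1=C[C@H](C)[C@@H](O[Si](CC)(CC)CC)C(C)(C)C1=O
F9 | step 16 | (1S,2R)-2-[(tert-butoxycarbonyl)amino]-3-methoxy-1-[(3S,4R)-3,5,5-trimethyl-6-oxo-4-(triethylsilyloxy)cyclohex-1-en-1-yl]propyl (4E,7R,9S)-7-methoxy-9-methylhexadec-4-enoate | CC(C)(C)OC(=O)N[C@H](COC)[C@@H](OC(=O)CC/C=C/C[C@@H](C[C@@H](C)CCCCCCC)OC)C1=C[C@H](C)[C@@H](O[Si](CC)(CC)CC)C(C)(C)C1=O
F10 | step 16 | (1S,2R)-2-amino-1-[(3S,4R)-4-hydroxy-3,5,5-trimethyl-6-oxocyclohex-1-en-1-yl]-3-methoxypropyl (4E,7R,9S)-7-methoxy-9-methylhexadec-4-enoate hydrochloride | Cl.N[C@H](COC)[C@@H](OC(=O)CC/C=C/C[C@@H](C[C@@H](C)CCCCCCC)OC)C1=C[C@H](C)[C@@H](O)C(C)(C)C1=O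
F11 | step 4 | (7R,9S)-1-[tert-butyl(dimethyl)silyl]oxy-9-methylhexadec-4-yn-7-ol | CCCCCCC[C@H](C)C[C@H](CC#CCCCO[Si](C)(C)C(C)(C)C)O
F12 | step 4 | tert-butyl{[(7R,9S)-7-methoxy-9-methylhexadec-4-yn-1-yl]oxy}dimethylsilane | CCCCCCC[C@H](C)C[C@H](CC#CCCCO[Si](C)(C)C(C)(C)C)OC
F13 | step 4 | tert-butyl{[(4E,7R,9S)-7-methoxy-9-methylhexadec-4-en-1-yl]oxy}dimethylsilane | CCCCCCC[C@H](C)C[C@H](C/C=C/CCCO[Si](C)(C)C(C)(C)C)OC
A1 | alternative 1 | (4S,5R)-5-hydroxy-4,6,6-trimethylcyclohex-2-en-1-one | O=C1C=C[C@H](C)[C@@H](O)C1(C)C
A2 | alternative 1 | (4E,7R,9S)-7-methoxy-N-[(2R)-1-methoxy-3-oxopropan-2-yl]-9-methylhexadec-4-enamide | CCCCCCC[C@H](C)C[C@H](C/C=C/CCC(=O)N[C@H](COC)C=O)OC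
A3 | alternative 2 | (4E,7R,9S)-N-[(2R,3S,7R,8R)-3,7-dihydroxy-1-methoxy-6,6,8-trimethyl-5,9-dioxononan-2-yl]-7-methoxy-9-methylhexadec-4-enamide | CCCCCCC[C@H](C)C[C@H](C/C=C/CCC(=O)N[C@H](COC)[C@@H](O)CC(=O)C(C)(C)[C@H](O)[C@@H](C)C=O)OC
A4 | alternative 3 | tert-butyl N-[(2R,3S,7R,8S)-3,7-dihydroxy-1-methoxy-6,6,8-trimethyl-4-methylidene-5-oxodec-9-en-2-yl]carbamate | CC(C)(C)OC(=O)N[C@H](COC)[C@@H](O)C(=C)C(=O)C(C)(C)[C@H](O)[C@@H](C)C=C
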